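Take a small charge, 0.10 M of starting material under gas held at 5.0 mM, and reckon what is left, not what is made.

| flask | starting material | gas phase | remark | time |
|---|---|---|---|---|
| autumn | 0.20 M | 5 mM (held) | run made earlier |  |
| flask | 0.10 M | 5.0 mM (held) |  | 8.0 min |

autumn run (percent of the starting material charged)

| time / min | target / % | starting material / % |
|---|---|---|
| 0.200 | 2.8 | 93.5 |
| 0.333 | 3.4 | 90.0 |
| 0.500 | 4.3 | 85.9 |
| 0.833 | 6.9 | 75.4 |
| 1.33 | 10.3 | 63.4 |
| 2.50 | 13.3 | 41.1 |

(scatter of a reading: 0.5 percentage points)

- at the start none of the gas phase is in solution

- how much target there is at 8.0 min, in percent of the starting material charged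
- concentration of dissolved gas in solution at 50 s, in percent of saturation
- the change that raises the amount of target at 8.0 min, in percent of the starting material charged most ("none" if none brings more than 2 percentage points) (north-west / north-east / none)
- amount of target at 8.0 min, in percent of the starting material charged, after north-west

- north-west: doubling the transfer coefficient of the gas phase, all else as stated
- north-east: doubling the saturation concentration of gas phase, all else as stated

**Fraction left.** In the autumn run, divide minus the logarithm of the fraction left by the time. This is the loss constant 0.356 min⁻¹ at 2.50 min, and the reading at 0.833 min gives 0.339 min⁻¹. That is a pseudo-first-order fall of [starting material]. I assume the same constant for the flask, where 5.81% then stays at 8.0 min.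

**Bound above.** By this reckoning the flask has lost 94.2%, a crude ceiling on target. In the autumn run the share of lost material found as target falls, from 28.0% at 0.833 min to 22.6% at 2.50 min. Holding that last share tightens my ceiling to 21.3%.

**Bound below.** Target per unit of starting material left climbs through the autumn run, reaching 32.4%. Holding it there gives my floor for the flask, 1.88%.

**The forecast.** It says 9% (5% to 14%), inside my bracket. It also gives 70% of saturation (40% to 95%), 8.5% (4% to 14%) after north-west, and best none: “More gas should not help, so I choose none.”

**The result.** The flask gives 12.2% target, inside the bracket, and 92.1% of saturation. Best is north-east, worth 4.8 percentage points; north-west adds 0.17 points, reaching 12.4%.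

    gas phase ⇌ dissolved gas, rate k1*(csat - [dissolved gas]) (kL = 28.1 min⁻¹)
    starting material + dissolved gas → target (k = 28.0 L mol⁻¹ min⁻¹)
    starting material → side product A (k = 0.222 min⁻¹)
    2 dissolved gas → self-condensation product (k = 29.9 L mol⁻¹ min⁻¹)
    starting material + target → side product B (k = 0.967 L mol⁻¹ min⁻¹)
    target → over-reaction product (k = 0.175 min⁻¹)

**Not at rest.** The reckoned 5.81% stands against 5.2% of starting material in the flask at 8.00 min, and the flask is still moving. At ten times the time, 80.0 min, starting material stands at 0% and target falls from 12.2% to 0%. Over-reaction product climbs from 19.0% to 33.0%, and side product A from 58.0% to 61.1%.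

**Neighbour flask.** Carry 0.356 min⁻¹ to the neighbour flask left until 3.0 min: it gives 34.4% left. The computed amount there is 33.8%.

The readings stem from a simulated flask with constants of no real substance.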